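**Plan**
1. Retrosynthesis: the two MOM ethers are removed first; ring D is then cut at C4′–O, C3′–C4″ and O–C2″, which leaves a C3′–C4′ aryne of the complete isoflavan and 3-methylbut-2-enal; ring C is cut at O1–C2 and C3–C4, which leaves a ring B arylacetyl imide and a ring A benzylic bromide.
2. Enabling feature: ring D is fused to ring B through C3′ (carbon) and C4′ (oxygen), and C3′ sits next to the C2′ oxygen; a C3′≡C4′ aryne flanked by that alkoxy group accepts a carbonyl oxygen at C4′ and carbon at C3′.
3. Forward order: the ring A fragment (C-prenylation, protection, benzylic bromide) and the ring B fragment (silylation at C3′ between the carbamate and MOM oxygens, homologation to the arylacetic acid) are joined at C3–C4.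
4. Ring C then closes by Mitsunobu etherification, the carbamate is exchanged for triflate, ring D closes last, and MOM removal ends the route.
5. Stereochemistry: the only stereocentre, C3 (S), comes from alkylation of the enolate of an (S)-4-benzyl-oxazolidinone imide and is not touched afterwards.

Key step: step 18

Remark: the SMILES is read as the (3S)-isoflavan. Isoflavan numbering is used: rings A and C form the chroman, ring B is the 3-aryl group, ring D is the dimethylpyran (double-primed atoms). MOM = methoxymethyl, prenyl = 3-methylbut-2-en-1-yl.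

**Ring A fragment**

Step 1
Reactants: 1 2,4-dihydroxybenzaldehyde; 2 prenyl bromide (1-bromo-3-methylbut-2-ene)
Product: 3 2,4-dihydroxy-3-(3-methylbut-2-en-1-yl)benzaldehyde
Conditions: KOH (10% aq), 0 °C to rt; chromatography
Reagents that add atoms: none
Why: nuclear C-prenylation of the phenoxide in water should favour the doubly activated C3 between the two oxygens; this is a known reaction of this aldehyde of only moderate efficiency, accepted because it is the first step on bulk materials, and the O-prenyl ether and C5 isomer are removed here.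

Step 2
Reactants: 3 2,4-dihydroxy-3-(3-methylbut-2-en-1-yl)benzaldehyde
Product: 4 2-hydroxy-4-(methoxymethoxy)-3-(3-methylbut-2-en-1-yl)benzaldehyde
Conditions: MOMCl (1.05 equiv), i-Pr2NEt, CH2Cl2, 0 °C
Reagents that add atoms: chloromethyl methyl ether, COCCl
Why: selective O-alkylation (acetal ether formation) should take place at the more acidic 4-OH, because the 2-OH is tied up in the hydrogen bond to the formyl group.

Step 3
Reactants: 4 2-hydroxy-4-(methoxymethoxy)-3-(3-methylbut-2-en-1-yl)benzaldehyde
Product: 5 4-(methoxymethoxy)-3-(3-methylbut-2-en-1-yl)-2-(prop-2-en-1-yloxy)benzaldehyde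
Conditions: allyl bromide, K2CO3, DMF, 50 °C
Reagents that add atoms: allyl bromide, C=CCBr
Why: Williamson etherification of the remaining phenol installs an allyl ether that survives hydride, enolate and bromination conditions and can later be removed by zerovalent palladium without acid or fluoride.

Step 4
Reactants: 5 4-(methoxymethoxy)-3-(3-methylbut-2-en-1-yl)-2-(prop-2-en-1-yloxy)benzaldehyde
Product: 6 [4-(methoxymethoxy)-3-(3-methylbut-2-en-1-yl)-2-(prop-2-en-1-yloxy)phenyl]methanol
Conditions: NaBH4, MeOH, 0 °C
Reagents that add atoms: none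
Why: borohydride reduction is chemoselective for the aldehyde and leaves both alkenes and the acetal ether untouched.

Step 5
Reactants: 6 [4-(methoxymethoxy)-3-(3-methylbut-2-en-1-yl)-2-(prop-2-en-1-yloxy)phenyl]methanol
Product: 7 1-(bromomethyl)-4-(methoxymethoxy)-3-(3-methylbut-2-en-1-yl)-2-(prop-2-en-1-yloxy)benzene
Conditions: CBr4, PPh3, CH2Cl2, −20 to 0 °C; filtered through basic alumina and used at once
Reagents that add atoms: tetrabromomethane, BrC(Br)(Br)Br
Why: the Appel reaction converts the benzylic alcohol to the bromide under neutral conditions that spare the MOM ether and the alkenes; the electron-rich bromide is not stored.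

**Ring B fragment**

Step 6
Reactants: 1 2,4-dihydroxybenzaldehyde
Product: 8 4-formyl-3-hydroxyphenyl diethylcarbamate
Conditions: Et2NCOCl (1.05 equiv), K2CO3, MeCN, 60 °C
Reagents that add atoms: N,N-diethylcarbamoyl chloride, CCN(CC)C(Cl)=O
Why: O-carbamoylation should be selective for the 4-OH, which is the more acidic and is not chelated to the formyl group.

Step 7
Reactants: 8 4-formyl-3-hydroxyphenyl diethylcarbamate
Product: 9 4-formyl-3-(methoxymethoxy)phenyl diethylcarbamate
Conditions: MOMCl, i-Pr2NEt, CH2Cl2, 0 °C to rt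
Reagents that add atoms: chloromethyl methyl ether, COCCl
Why: standard MOM ether formation of a salicylaldehyde hydroxyl gives the second ortho-directing group and the alkoxy group that will later flank the aryne.

Step 8
Reactants: 9 4-formyl-3-(methoxymethoxy)phenyl diethylcarbamate
Product: 10 4-ethynyl-3-(methoxymethoxy)phenyl diethylcarbamate
Conditions: dimethyl (1-diazo-2-oxopropyl)phosphonate, K2CO3, MeOH, 0 °C to rt
Reagents that add atoms: dimethyl (1-diazo-2-oxopropyl)phosphonate, COP(=O)(OC)C(=[N+]=[N-])C(C)=O
Why: the Seyferth–Gilbert homologation in its Ohira–Bestmann form turns the aldehyde into the terminal alkyne under conditions mild enough for the dialkyl carbamate, and the alkyne is a masked acetic acid side chain that tolerates organolithium base.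

Step 9
Reactants: 10 4-ethynyl-3-(methoxymethoxy)phenyl diethylcarbamate
Product: 12 3-(methoxymethoxy)-2-(trimethylsilyl)-4-[(trimethylsilyl)ethynyl]phenyl diethylcarbamate, via dilithio species 11 (not isolated)
Conditions: s-BuLi (2.3 equiv), TMEDA, THF, −78 °C; Me3SiCl (3 equiv), −78 °C to rt
Reagents that add atoms: chlorotrimethylsilane, C[Si](C)(C)Cl
Why: the first equivalent of base gives the acetylide, the second performs directed ortho-metalation at the ring position flanked by the carbamate and MOM groups (cooperative direction), and both carbanions are silylated while the low temperature suppresses the anionic ortho-Fries shift.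

Step 10
Reactants: 12 3-(methoxymethoxy)-2-(trimethylsilyl)-4-[(trimethylsilyl)ethynyl]phenyl diethylcarbamate
Product: 15 [4-(diethylcarbamoyloxy)-2-(methoxymethoxy)-3-(trimethylsilyl)phenyl]acetic acid, via alkenylborane 13 (not isolated), via acylsilane 14 (not isolated)
Conditions: Cy2BH (from BH3·SMe2 and cyclohexene), THF, 0 °C to rt; then NaOH, H2O2, H2O, 0 to 40 °C; work-up at pH 4
Reagents that add atoms: hydrogen peroxide, OO
Why: hydroboration–oxidation of a 1-silylalkyne should place boron on the silicon-bearing carbon (away from the aryl group), oxidation gives the acylsilane and alkaline peroxide cleaves it to the carboxylic acid, while the aryl C–Si bond and the carbamate are inert to these conditions.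

Step 11
Reactants: 15 [4-(diethylcarbamoyloxy)-2-(methoxymethoxy)-3-(trimethylsilyl)phenyl]acetic acid; 16 (S)-4-benzyl-1,3-oxazolidin-2-one
Product: 18 (4S)-4-benzyl-3-{[4-(diethylcarbamoyloxy)-2-(methoxymethoxy)-3-(trimethylsilyl)phenyl]acetyl}-1,3-oxazolidin-2-one, via mixed anhydride 17 (not isolated)
Conditions: t-BuCOCl, Et3N, THF, −20 °C; then 16, LiCl, rt
Reagents that add atoms: none
Why: N-acylation of the oxazolidinone through the mixed pivalic anhydride with LiCl activation is the standard way to arylacetyl imides and needs no strong base.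

**Assembly**

Step 12
Reactants: 18 (4S)-4-benzyl-3-{[4-(diethylcarbamoyloxy)-2-(methoxymethoxy)-3-(trimethylsilyl)phenyl]acetyl}-1,3-oxazolidin-2-one; 7 1-(bromomethyl)-4-(methoxymethoxy)-3-(3-methylbut-2-en-1-yl)-2-(prop-2-en-1-yloxy)benzene
Product: 20 (4S)-4-benzyl-3-{(2S)-2-[4-(diethylcarbamoyloxy)-2-(methoxymethoxy)-3-(trimethylsilyl)phenyl]-3-[4-(methoxymethoxy)-3-(3-methylbut-2-en-1-yl)-2-(prop-2-en-1-yloxy)phenyl]propanoyl}-1,3-oxazolidin-2-one, via sodium enolate 19 (not isolated)
Conditions: NaN(SiMe3)2 (1.05 equiv), THF, −78 °C; then 7, −78 to −40 °C; chromatography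
Reagents that add atoms: none
Why: in this Evans alkylation the chelated (Z)-sodium enolate is attacked by the benzylic bromide on the face opposite the C4 benzyl group of the auxiliary, which sets the future C3 as S; a slight deficit of base guards against epimerisation and the minor diastereomer is removed by chromatography.

Step 13
Reactants: 20 the alkylated imide
Product: 21 4-{(2S)-1-hydroxy-3-[4-(methoxymethoxy)-3-(3-methylbut-2-en-1-yl)-2-(prop-2-en-1-yloxy)phenyl]propan-2-yl}-3-(methoxymethoxy)-2-(trimethylsilyl)phenyl diethylcarbamate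
Conditions: LiBH4, MeOH (1 equiv), THF, 0 °C
Reagents that add atoms: none
Why: reductive cleavage of the imide by borohydride gives the primary alcohol and the recoverable auxiliary without enolisation of the α-aryl centre, and the aryl carbamate is not reduced by this reagent.

Step 14
Reactants: 21 the allyl-protected alcohol
Product: 22 4-{(2S)-1-hydroxy-3-[2-hydroxy-4-(methoxymethoxy)-3-(3-methylbut-2-en-1-yl)phenyl]propan-2-yl}-3-(methoxymethoxy)-2-(trimethylsilyl)phenyl diethylcarbamate
Conditions: Pd(PPh3)4 (5 mol %), morpholine, THF, rt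
Reagents that add atoms: none
Why: in this Tsuji–Trost deallylation zerovalent palladium ionises only the aryl allyl ether and morpholine traps the allyl unit; the prenyl group has no leaving group, and the silyl, MOM and carbamate groups do not react.

Step 15
Reactants: 22 the phenol alcohol
Product: 23 (3S)-7,2′-bis(methoxymethoxy)-8-prenyl-3′-(trimethylsilyl)isoflavan-4′-yl diethylcarbamate
Conditions: PPh3, DIAD, THF (0.02 M), 0 °C to rt
Reagents that add atoms: none
Why: intramolecular Mitsunobu etherification closes ring C by 6-exo-tet displacement at the primary carbon by the ring A phenol; the stereocentre is not a reacting centre, and the MOM ether on the 2′-oxygen excludes the competing five-membered ether.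

Step 16
Reactants: 23 the isoflavan carbamate
Product: 24 (3S)-7,2′-bis(methoxymethoxy)-8-prenyl-3′-(trimethylsilyl)isoflavan-4′-ol
Conditions: LiAlH4, THF, 0 °C to reflux
Reagents that add atoms: none
Why: hydride cleavage of the aryl carbamate frees the 4′-phenol under non-acidic conditions, which matters because the electron-rich aryl C–Si bond would be at risk of protodesilylation in acid; nothing else in 23 is reducible.

Step 17
Reactants: 24 the ortho-silyl phenol
Product: 25 (3S)-7,2′-bis(methoxymethoxy)-8-prenyl-3′-(trimethylsilyl)isoflavan-4′-yl trifluoromethanesulfonate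
Conditions: PhNTf2, DBU, MeCN, rt
Reagents that add atoms: N-phenylbis(trifluoromethanesulfonimide), O=S(=O)(N(c1ccccc1)S(=O)(=O)C(F)(F)F)C(F)(F)F
Why: O-sulfonylation of the hindered phenoxide with the mild triflimide reagent is the usual last step towards ortho-silylaryl triflates and involves no fluoride or acid.

Step 18
Reactants: 25 the ortho-silylaryl triflate; 26 3-methylbut-2-enal
Product: 30 (3S)-3-[5-(methoxymethoxy)-2,2-dimethyl-2H-chromen-6-yl]-7-(methoxymethoxy)-8-(3-methylbut-2-en-1-yl)chromane (bis-MOM ether of the target), via aryne 27 (not isolated), via benzoxete 28 (not isolated), via ortho-quinone methide 29 (not isolated)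
Conditions: CsF (3 equiv), 26 (10 equiv), MeCN, rt; 25 added over 4 h
Reagents that add atoms: none
Why: Fluoride removes the C3′ silyl group and the aryl anion expels the C4′ triflate to give aryne 27; the carbonyl oxygen of 26 then adds at C4′, the aryne carbon remote from the 2′-OMOM group, and the C3′ anion, stabilised by the adjacent C2′–O bond, closes onto the carbonyl carbon to give benzoxete 28 (formal [2+2]). 28 opens to the vinyl ortho-quinone methide 29, and ring D closes by thermal disrotatory 6π-oxa-electrocyclisation of the O=C4′–C3′=CH–CH=CMe2 array, the oxygen bonding to the dimethyl-bearing carbon. The closest known reaction type is the synthesis of 2H-chromenes from ortho-silylaryl triflates and α,β-unsaturated aldehydes under fluoride. No stereocentre is formed, and C3 lies outside the reacting array and is not acidic under these conditions. The step needs the C4′–O/C3′–C sense of addition, which the 2′-alkoxy group flanking the triple bond should secure in the way known for 3-methoxybenzyne. It also needs the enal to outrun an ene reaction of the prenyl group and capture of 29 by a second aryne, which the large excess of 26 and the slow release of the aryne should secure.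

Step 19
Reactants: 30 the bis-MOM ether
Product: 31 (3S)-3-(5-hydroxy-2,2-dimethyl-2H-chromen-6-yl)-8-(3-methylbut-2-en-1-yl)chroman-7-ol (target)
Conditions: HCl (2 M in MeOH), rt to 40 °C, monitored and stopped at full conversion
Reagents that add atoms: none
Why: acid-catalysed solvolysis of the two aryl MOM acetals is routine for prenylated phenols and is run dilute and cool so that the prenyl and chromene double bonds are not protonated.

**Compound list**
1 | 2,4-dihydroxybenzaldehyde | O=Cc1ccc(O)cc1O | starting material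
2 | prenyl bromide (1-bromo-3-methylbut-2-ene) | CC(C)=CCBr | starting material
3 | 2,4-dihydroxy-3-(3-methylbut-2-en-1-yl)benzaldehyde | O=Cc1ccc(O)c(CC=C(C)C)c1O | intermediate
4 | 2-hydroxy-4-(methoxymethoxy)-3-(3-methylbut-2-en-1-yl)benzaldehyde | O=Cc1ccc(OCOC)c(CC=C(C)C)c1O | intermediate
5 | 4-(methoxymethoxy)-3-(3-methylbut-2-en-1-yl)-2-(prop-2-en-1-yloxy)benzaldehyde | O=Cc1ccc(OCOC)c(CC=C(C)C)c1OCC=C | intermediate
6 | [4-(methoxymethoxy)-3-(3-methylbut-2-en-1-yl)-2-(prop-2-en-1-yloxy)phenyl]methanol | OCc1ccc(OCOC)c(CC=C(C)C)c1OCC=C | intermediate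
7 | 1-(bromomethyl)-4-(methoxymethoxy)-3-(3-methylbut-2-en-1-yl)-2-(prop-2-en-1-yloxy)benzene | BrCc1ccc(OCOC)c(CC=C(C)C)c1OCC=C | intermediate
8 | 4-formyl-3-hydroxyphenyl diethylcarbamate | CCN(CC)C(=O)Oc1ccc(C=O)c(O)c1 | intermediate
9 | 4-formyl-3-(methoxymethoxy)phenyl diethylcarbamate | CCN(CC)C(=O)Oc1ccc(C=O)c(OCOC)c1 | intermediate
10 | 4-ethynyl-3-(methoxymethoxy)phenyl diethylcarbamate | CCN(CC)C(=O)Oc1ccc(C#C)c(OCOC)c1 | intermediate
11 | dilithio species (lithium acetylide, ring lithiated between the two oxygens; not isolated) | CCN(CC)C(=O)Oc1ccc(C#C[Li])c(OCOC)c1[Li] | intermediate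
12 | 3-(methoxymethoxy)-2-(trimethylsilyl)-4-[(trimethylsilyl)ethynyl]phenyl diethylcarbamate | CCN(CC)C(=O)Oc1ccc(C#C[Si](C)(C)C)c(OCOC)c1[Si](C)(C)C | intermediate
13 | (Z)-alkenylborane, 4-[2-(dicyclohexylboranyl)-2-(trimethylsilyl)ethenyl]-3-(methoxymethoxy)-2-(trimethylsilyl)phenyl diethylcarbamate (not isolated) | CCN(CC)C(=O)Oc1ccc(/C=C(\[Si](C)(C)C)B(C2CCCCC2)C2CCCCC2)c(OCOC)c1[Si](C)(C)C | intermediate
14 | acylsilane, 3-(methoxymethoxy)-4-[2-oxo-2-(trimethylsilyl)ethyl]-2-(trimethylsilyl)phenyl diethylcarbamate (not isolated) | CCN(CC)C(=O)Oc1ccc(CC(=O)[Si](C)(C)C)c(OCOC)c1[Si](C)(C)C | intermediate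
15 | [4-(diethylcarbamoyloxy)-2-(methoxymethoxy)-3-(trimethylsilyl)phenyl]acetic acid | CCN(CC)C(=O)Oc1ccc(CC(=O)O)c(OCOC)c1[Si](C)(C)C | intermediate
16 | (S)-4-benzyl-1,3-oxazolidin-2-one | O=C1N[C@@H](Cc2ccccc2)CO1 | starting material
17 | mixed anhydride of 15 with pivalic acid (not isolated) | CCN(CC)C(=O)Oc1ccc(CC(=O)OC(=O)C(C)(C)C)c(OCOC)c1[Si](C)(C)C | intermediate
18 | (4S)-4-benzyl-3-{[4-(diethylcarbamoyloxy)-2-(methoxymethoxy)-3-(trimethylsilyl)phenyl]acetyl}-1,3-oxazolidin-2-one | CCN(CC)C(=O)Oc1ccc(CC(=O)N2[C@@H](Cc3ccccc3)COC2=O)c(OCOC)c1[Si](C)(C)C | intermediate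
19 | sodium (Z)-enolate of 18 (not isolated) | [Na+].CCN(CC)C(=O)Oc1ccc(/C=C(\[O-])N2[C@@H](Cc3ccccc3)COC2=O)c(OCOC)c1[Si](C)(C)C | intermediate
20 | (4S)-4-benzyl-3-{(2S)-2-[4-(diethylcarbamoyloxy)-2-(methoxymethoxy)-3-(trimethylsilyl)phenyl]-3-[4-(methoxymethoxy)-3-(3-methylbut-2-en-1-yl)-2-(prop-2-en-1-yloxy)phenyl]propanoyl}-1,3-oxazolidin-2-one | O=C(N1[C@@H](Cc2ccccc2)COC1=O)[C@H](c1ccc(OC(=O)N(CC)CC)c([Si](C)(C)C)c1OCOC)Cc1ccc(OCOC)c(CC=C(C)C)c1OCC=C | intermediate
21 | 4-{(2S)-1-hydroxy-3-[4-(methoxymethoxy)-3-(3-methylbut-2-en-1-yl)-2-(prop-2-en-1-yloxy)phenyl]propan-2-yl}-3-(methoxymethoxy)-2-(trimethylsilyl)phenyl diethylcarbamate | OC[C@H](c1ccc(OC(=O)N(CC)CC)c([Si](C)(C)C)c1OCOC)Cc1ccc(OCOC)c(CC=C(C)C)c1OCC=C | intermediate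
22 | 4-{(2S)-1-hydroxy-3-[2-hydroxy-4-(methoxymethoxy)-3-(3-methylbut-2-en-1-yl)phenyl]propan-2-yl}-3-(methoxymethoxy)-2-(trimethylsilyl)phenyl diethylcarbamate | OC[C@H](c1ccc(OC(=O)N(CC)CC)c([Si](C)(C)C)c1OCOC)Cc1ccc(OCOC)c(CC=C(C)C)c1O | intermediate
23 | (3S)-7,2′-bis(methoxymethoxy)-8-prenyl-3′-(trimethylsilyl)isoflavan-4′-yl diethylcarbamate | CC(C)=CCc1c(OCOC)ccc2c1OC[C@H](c1ccc(OC(=O)N(CC)CC)c([Si](C)(C)C)c1OCOC)C2 | intermediate
24 | (3S)-7,2′-bis(methoxymethoxy)-8-prenyl-3′-(trimethylsilyl)isoflavan-4′-ol | CC(C)=CCc1c(OCOC)ccc2c1OC[C@H](c1ccc(O)c([Si](C)(C)C)c1OCOC)C2 | intermediate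
25 | (3S)-7,2′-bis(methoxymethoxy)-8-prenyl-3′-(trimethylsilyl)isoflavan-4′-yl trifluoromethanesulfonate | CC(C)=CCc1c(OCOC)ccc2c1OC[C@H](c1ccc(OS(=O)(=O)C(F)(F)F)c([Si](C)(C)C)c1OCOC)C2 | intermediate
26 | 3-methylbut-2-enal | CC(C)=CC=O | starting material
27 | (3S)-7,2′-bis(methoxymethoxy)-8-prenyl-3′,4′-didehydroisoflavan, the C3′–C4′ aryne (not isolated) | CC(C)=CCc1c(OCOC)ccc2c1OC[C@H](C1=C(OCOC)C#CC=C1)C2 | intermediate
28 | 2H-benzoxete fused at C3′–C4′, oxygen on C4′, CH(CH=CMe2) on C3′ (not isolated) | CC(C)=CCc1c(OCOC)ccc2c1OC[C@H](c1ccc3OC(C=C(C)C)c3c1OCOC)C2 | intermediate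
29 | vinyl ortho-quinone methide, C4′=O and C3′=CH–CH=CMe2 (not isolated) | CC(C)=CCc1c(OCOC)ccc2c1OC[C@H](C1=C(OCOC)C(=CC=C(C)C)C(=O)C=C1)C2 | intermediate
30 | (3S)-3-[5-(methoxymethoxy)-2,2-dimethyl-2H-chromen-6-yl]-7-(methoxymethoxy)-8-(3-methylbut-2-en-1-yl)chromane | CC(C)=CCc1c(OCOC)ccc2c1OC[C@H](c1ccc3c(c1OCOC)C=CC(C)(C)O3)C2 | intermediate
31 | (3S)-3-(5-hydroxy-2,2-dimethyl-2H-chromen-6-yl)-8-(3-methylbut-2-en-1-yl)chroman-7-ol | CC(C)=CCc1c(O)ccc2c1OC[C@H](c1ccc3c(c1O)C=CC(C)(C)O3)C2 | target

**Totals**
Total step count: 19. Longest linear sequence: 14 steps (steps 6 to 11, then 12 to 19, from 2,4-dihydroxybenzaldehyde).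

**Steps most likely to fail**

1. Step 18. The aryne may be consumed by an ene reaction with a prenyl group of another molecule or by addition to the quinone methide, and fluoride may dienolise the enal so that it condenses with itself; each pathway outruns the [2+2] addition. The fallback sets out from 25 and builds ring D in stages. 25 is treated with CsF in N,N-dimethylformamide as solvent, so that the aryne inserts into the formamide C=O bond with the same orientation (oxygen at C4′, carbon at C3′). Aqueous work-up should give the salicylaldehyde (3S)-4′-hydroxy-7,2′-bis(methoxymethoxy)-8-prenylisoflavan-3′-carbaldehyde F1. Addition of excess 2-methylprop-1-enylmagnesium bromide (THF, 0 °C) should give the ortho-hydroxybenzylic allylic alcohol (3S)-3′-(1-hydroxy-3-methylbut-2-en-1-yl)-7,2′-bis(methoxymethoxy)-8-prenylisoflavan-4′-ol F2. Warming F2 in toluene with a trace of pyridinium p-toluenesulfonate should cause loss of water to quinone methide 29 and electrocyclisation, and the route is rejoined at 30.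

2. Step 10. Boron may add with the wrong orientation next to the ortho-substituted aryl group, or the oxidation may stall at the acylsilane or end in protodesilylation, so that the acid is not formed cleanly. The fallback sets out from 12 and reaches the acid through the aldehyde. K2CO3 in MeOH at rt should cleave only the alkynyl C–Si bond and give 4-ethynyl-3-(methoxymethoxy)-2-(trimethylsilyl)phenyl diethylcarbamate F3. Anti-Markovnikov hydroboration with Cy2BH and buffered oxidation with NaBO3 should give the arylacetaldehyde 3-(methoxymethoxy)-4-(2-oxoethyl)-2-(trimethylsilyl)phenyl diethylcarbamate F4. Pinnick oxidation (NaClO2, NaH2PO4, 2-methylbut-2-ene, t-BuOH/H2O) then rejoins the route at 15.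

3. Step 19. Protonation of the prenyl or chromene double bond may compete with acetal cleavage, leading to cyclisation of the 7-hydroxyl onto the prenyl group or to solvent addition before both MOM groups are gone. The fallback sets out from 30 and replaces protic solvolysis by silyl transfer under basic buffering. Me3SiOTf with 2,2′-bipyridyl (CH2Cl2, 0 °C to rt) should convert both aryl MOM ethers into the bis(trimethylsilyl) ether of the target F5. Brief treatment with K2CO3 in MeOH at 0 °C then rejoins the route at 31.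

**Further compounds**
F1 | step 18 | (3S)-4′-hydroxy-7,2′-bis(methoxymethoxy)-8-prenylisoflavan-3′-carbaldehyde | CC(C)=CCc1c(OCOC)ccc2c1OC[C@H](c1ccc(O)c(C=O)c1OCOC)C2
F2 | step 18 | (3S)-3′-(1-hydroxy-3-methylbut-2-en-1-yl)-7,2′-bis(methoxymethoxy)-8-prenylisoflavan-4′-ol, both carbinol epimers | CC(C)=CCc1c(OCOC)ccc2c1OC[C@H](c1ccc(O)c(C(O)C=C(C)C)c1OCOC)C2
F3 | step 10 | 4-ethynyl-3-(methoxymethoxy)-2-(trimethylsilyl)phenyl diethylcarbamate | CCN(CC)C(=O)Oc1ccc(C#C)c(OCOC)c1[Si](C)(C)C
F4 | step 10 | 3-(methoxymethoxy)-4-(2-oxoethyl)-2-(trimethylsilyl)phenyl diethylcarbamate | CCN(CC)C(=O)Oc1ccc(CC=O)c(OCOC)c1[Si](C)(C)C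
F5 | step 19 | bis(trimethylsilyl) ether of the target | CC(C)=CCc1c(O[Si](C)(C)C)ccc2c1OC[C@H](c1ccc3c(c1O[Si](C)(C)C)C=CC(C)(C)O3)C2
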